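All runs are simulated with constants of no real substance, noise included.

Of the charge in the south-east run, a leftover of 7.5 % stands as open intermediate at 8.00 min, far more than the 0.1 % of target. The north-west run has the same gas and feed time but a larger charge, and it shows less at that time: 5.7 %.

| flask | substrate | gas | remark | time |
|---|---|---|---|---|
| south-east | 0.070 M (fed, over 6.0 min) | 2.3 mM (held) | run made earlier |  |
| north-west | 0.11 M (fed, over 6.0 min) | 2.3 mM (held) | run made earlier |  |
| flask | 0.050 M (fed, over 6.0 min) | 2.3 mM (held) |  | 20 min |

| run | time / min | open intermediate / % | target / % |
|---|---|---|---|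
| south-east | 1.50 | 2.3 | 0 |
| south-east | 3.00 | 6.7 | 0 |
| south-east | 8.00 | 7.5 | 0.1 |
| south-east | 15.0 | 4.3 | 0.2 |
| north-west | 1.50 | 2.5 | 0.7 |
| north-west | 3.00 | 4.8 | 0 |
| north-west | 8.00 | 5.7 | 0 |
| north-west | 15.0 | 4.3 | 0 |

(each reading ± 0.5 percentage points)

- at the start none of the gas is in solution
- percentages count the whole charge, also what has not yet gone in

1. the moment within 20 min at which there is most open intermediate
2. the amount of open intermediate, in percent of the substrate charged, at that time

I read the open intermediate as a tank whose drain grows with the square of the level. In such a quasi-steady state the level follows the square root of the supply, so with gas, feed time and moment held the percentage falls as the charge rises. I therefore freeze one quantity at a given time. The square of the fraction times the charge comes to 0.394 mM in the south-east run and 0.357 mM in the north-west run. Their mean, 0.376 mM, carries the scatter of those readings and is my balance concentration, [open intermediate]² over the charge. This flask has a smaller charge than the south-east run, so my reckoning puts it higher at 8.00 min: 8.67 %, against 7.5 % there.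

The forecast gives a peak of 8.8 % at 7.5 min, on the grounds that “The peak should fall shortly after feeding ends”. Mine is a figure for 8.00 min, not for the peak.

The flask peaks at 6.39 min with 9.90 %.

    2 open intermediate → homo product (k = 1.49 L mol⁻¹ s⁻¹)
    gas ⇌ partner, rate k2*(csat - [partner]) (kL = 0.155 s⁻¹)
    partner → second intermediate (k = 0.00106 s⁻¹)
    open intermediate + second intermediate ⇌ target (K = 7.00 L mol⁻¹, k = 2.60 L mol⁻¹ s⁻¹)
    substrate → open intermediate (k = 0.00225 s⁻¹)

At that peak the balance concentration of the flask is 0.490 mM, above the 0.376 mM I read from the two earlier runs at the later time of 8.00 min. The forecast's peak is lower and later than this one. I carry the peak value to the neighbouring flask, which differs in holding 0.020 M of substrate. The reckoning gives 15.7 % at its peak, and that flask reaches 15.3 %.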